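The benzene ring is read as a twofold aryne built around the C5 methoxy group. A symmetric bis(silyl triflate) made from 5-methoxyresorcinol first releases the C4a≡C8a aryne, which takes up 3-methylbut-2-enal: a [2+2] addition forms O1–C8a and C4–C4a, the benzoxete opens to an o-quinone methide, and oxa-6π closure completes the 2,2-dimethyl-2H-pyran ring in one operation. The step exploits the C5–OMe group beside C4a, which polarises the aryne so that oxygen enters at C8a. The silyl triflate that survives then gives the C6≡C7 aryne, into which 4-methoxyphenylacetic acid inserts to set the C6 acyl and C7 hydroxyl groups.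

Key step: step 3

Remark: the target has no stereocentre; ring atoms are numbered as in 2H-chromene (O1, C2, C3, C4, C4a, C5, C6, C7, C8, C8a), and compounds 1, 6 and 11 are taken as commercially available.

Step 1
Reactants: 1 5-methoxybenzene-1,3-diol
Product: 2 4,6-dibromo-5-methoxybenzene-1,3-diol
Conditions: NBS (2.05 equiv), MeCN, −30 °C to 0 °C
Reagents that add atoms: N-bromosuccinimide, O=C1CCC(=O)N1Br
Why: Electrophilic aromatic bromination in which each bromine should enter para to one hydroxyl and ortho to the methoxy group (the positions that also take acyl and formyl electrophiles in this ring), while the carbon between the two hydroxyls reacts last, as in the 4,6-dibromination of resorcinol.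

Step 2
Reactants: 2 4,6-dibromo-5-methoxybenzene-1,3-diol
Product: 5 5-methoxy-4,6-bis(trimethylsilyl)-1,3-phenylene bis(trifluoromethanesulfonate), via bis(trimethylsilyl) ether 3 (not isolated), via dilithium bis(phenoxide) 4 (not isolated)
Conditions: HMDS, THF, 70 °C, then evaporation; n-BuLi (2.2 equiv), THF, −100 °C to −78 °C; Tf2O (2.4 equiv), −100 °C to rt
Reagents that add atoms: hexamethyldisilazane, C[Si](C)(C)N[Si](C)(C)C; trifluoromethanesulfonic anhydride, O=S(=O)(OS(=O)(=O)C(F)(F)F)C(F)(F)F
Why: One-pot O-silylation, double bromine–lithium exchange and double anionic 1,3-O→C silyl migration (retro-Brook rearrangement) should place each silicon exactly where a bromine stood, and Tf2O then traps the dilithium bis(phenoxide), which is the standard route to o-silylaryl triflates applied twice on a symmetric ring.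

Step 3
Reactants: 5 5-methoxy-4,6-bis(trimethylsilyl)-1,3-phenylene bis(trifluoromethanesulfonate); 6 3-methylbut-2-enal
Product: 10 5-methoxy-2,2-dimethyl-6-(trimethylsilyl)-2H-chromen-7-yl trifluoromethanesulfonate, via aryne 7 (not isolated), via benzoxete 8 (not isolated), via o-quinone methide 9 (not isolated)
Conditions: 6 (5 equiv), CsF (1.1 equiv, added in portions), MeCN, 0 °C to rt
Reagents that add atoms: none
Why: Fluoride attacks one of the two equivalent silicon atoms of 5 and 1,2-elimination of triflate gives aryne 7 (C4a≡C8a); the carbonyl oxygen of 6 bonds to C8a and the carbonyl carbon to C4a in an asynchronous [2+2] cycloaddition that closes the four-membered ring of benzoxete 8, conrotatory 4π ring opening cleaves its O–CH bond to give o-quinone methide 9, and thermal disrotatory oxa-6π electrocyclisation (O1–C2) closes the pyran ring. The closest known reaction type is the annulation of arynes with α,β-unsaturated aldehydes to 2H-chromenes, a relative of aryne insertion into the C=O bond of formamides. No stereocentre remains, because the benzoxete carbon of 8 is racemic and becomes sp2 in 9, and C2 carries two methyl groups. Regioselectivity is required and is secured by the C5 methoxy group next to C4a, whose inductive effect distorts the aryne so that the nucleophilic oxygen attacks the distal carbon C8a while the developing carbanion sits at C4a, ortho to OMe. Mono-selectivity is also required: fluoride is limiting, the first desilylation relieves the strain of two SiMe3 groups crowding the methoxy group, and in 10 an ether oxygen has replaced a triflyloxy group para to the remaining C6–Si bond, which should slow a second elimination. Capture of 9 by a second aryne should be outrun by the intramolecular 6π closure and by the excess of 6.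

Step 4
Reactants: 10 5-methoxy-2,2-dimethyl-6-(trimethylsilyl)-2H-chromen-7-yl trifluoromethanesulfonate; 11 2-(4-methoxyphenyl)acetic acid
Product: 13 1-(7-hydroxy-5-methoxy-2,2-dimethyl-2H-chromen-6-yl)-2-(4-methoxyphenyl)ethan-1-one, via aryne 12 (not isolated)
Conditions: 11 (1.5 equiv), CsF (4 equiv), THF, 125 °C (sealed tube); aq NH4Cl
Reagents that add atoms: none
Why: Fluoride-induced elimination should give aryne 12 (C6≡C7), the carboxylate oxygen of deprotonated 11 adds to C7 (distal to the C5 methoxy group) and the C6 carbanion takes the acyl group from oxygen through a four-membered transition structure (aryne insertion into the C–O bond of a carboxylic acid, an anionic Fries-type acyl shift), so that the o-hydroxyaryl ketone is formed directly without protecting groups.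

Compound list
1 | 5-methoxybenzene-1,3-diol (5-methoxyresorcinol) | COc1cc(O)cc(O)c1 | starting material
2 | 4,6-dibromo-5-methoxybenzene-1,3-diol | COc1c(Br)c(O)cc(O)c1Br | intermediate
3 | 4,6-dibromo-5-methoxy-1,3-bis(trimethylsilyloxy)benzene | COc1c(Br)c(O[Si](C)(C)C)cc(O[Si](C)(C)C)c1Br | intermediate
4 | dilithium 5-methoxy-4,6-bis(trimethylsilyl)benzene-1,3-diolate | COc1c([Si](C)(C)C)c([O-])cc([O-])c1[Si](C)(C)C.[Li+].[Li+] | intermediate
5 | 5-methoxy-4,6-bis(trimethylsilyl)-1,3-phenylene bis(trifluoromethanesulfonate) | COc1c([Si](C)(C)C)c(OS(=O)(=O)C(F)(F)F)cc(OS(=O)(=O)C(F)(F)F)c1[Si](C)(C)C | intermediate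
6 | 3-methylbut-2-enal | CC(C)=CC=O | starting material
7 | 4,5-didehydro-3-methoxy-2-(trimethylsilyl)phenyl trifluoromethanesulfonate (aryne C4a≡C8a) | COC1=C([Si](C)(C)C)C(OS(=O)(=O)C(F)(F)F)=CC#C1 | intermediate
8 | 3-methoxy-2-(2-methylprop-1-en-1-yl)-4-(trimethylsilyl)-2H-benzo[b]oxet-5-yl trifluoromethanesulfonate (racemic) | COc1c([Si](C)(C)C)c(OS(=O)(=O)C(F)(F)F)cc2c1C(C=C(C)C)O2 | intermediate
9 | (4Z)-3-methoxy-4-(3-methylbut-2-en-1-ylidene)-5-oxo-2-(trimethylsilyl)cyclohexa-2,6-dien-1-yl trifluoromethanesulfonate (o-quinone methide) | COC1=C([Si](C)(C)C)C(OS(=O)(=O)C(F)(F)F)=CC(=O)/C1=C\C=C(C)C | intermediate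
10 | 5-methoxy-2,2-dimethyl-6-(trimethylsilyl)-2H-chromen-7-yl trifluoromethanesulfonate | COc1c([Si](C)(C)C)c(OS(=O)(=O)C(F)(F)F)cc2c1C=CC(C)(C)O2 | intermediate
11 | 2-(4-methoxyphenyl)acetic acid | COc1ccc(CC(=O)O)cc1 | starting material
12 | 6,7-didehydro-5-methoxy-2,2-dimethyl-2H-chromene (aryne C6≡C7) | COC1=C2C=CC(C)(C)OC2=CC#C1 | intermediate
13 | 1-(7-hydroxy-5-methoxy-2,2-dimethyl-2H-chromen-6-yl)-2-(4-methoxyphenyl)ethan-1-one | COc1ccc(CC(=O)c2c(O)cc3c(c2OC)C=CC(C)(C)O3)cc1 | target

Total step count: 4. Longest linear sequence: 4 steps (1 → 2 → 5 → 10 → 13).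

Steps most likely to fail

1. Step 3 (key step). The fluoride-induced elimination may not stop after one aryne, so that 10 is unmasked again while 5 is still present. The weakly nucleophilic aldehyde oxygen of 6 may also lose aryne 7 to fluoride, to triflate transfer or to quinone methide 9. Fallback, setting out from 5 and coming back at 10: the annulation is staged with a stronger carbonyl acceptor. CsF in N,N-dimethylformamide should convert 5 through aryne 7 into the amino-o-quinone methide F1 (not isolated). Its phenoxide-like oxygen lies para to the remaining C–Si bond and should block a second elimination. Aqueous work-up hydrolyses it to the salicylaldehyde 4-formyl-5-hydroxy-3-methoxy-2-(trimethylsilyl)phenyl trifluoromethanesulfonate F2. 2-Methylprop-1-enylmagnesium bromide (2.2 equiv, THF, −78 °C) should add to the aldehyde to give the allylic alcohol F3. Heating in toluene (110 °C) should dehydrate it to o-quinone methide 9, which closes to 10.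

2. Step 4. The C6 carbanion may be protonated before the O-to-C acyl shift, leaving an aryl ester with hydrogen at C6, and the product phenoxide may be arylated by aryne 12. Fallback, setting out from 10 and coming back at 13: CsF in N,N-dimethylformamide should convert 10 through aryne 12 into the amino-o-quinone methide F4 (not isolated). Work-up hydrolyses it to 7-hydroxy-5-methoxy-2,2-dimethyl-2H-chromene-6-carbaldehyde F5, with the same regiochemical control by the C5 methoxy group. 4-Methoxybenzylmagnesium chloride (2.5 equiv, THF, 0 °C) should give the benzylic carbinol F6. MnO2 (CH2Cl2, rt) should then oxidise the benzylic alcohol to ketone 13.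

3. Step 2. The second bromine–lithium exchange or the second silyl migration may stall in the crowded region around the methoxy group, or the aryllithium may be protonated before migration, and triflation of the hindered phenoxides may be slow. Fallback, setting out from 2 and coming back at 5: the C–Si bonds are made by external silylation instead of anionic migration. Benzyl bromide and K2CO3 (DMF, rt) should give the bis(benzyl ether) F7. t-BuLi (4.2 equiv, THF, −78 °C) followed by Me3SiCl should give the bis(silane) F8. Hydrogenolysis (H2, Pd/C, EtOAc) under neutral conditions should free the diol F9. Tf2O and pyridine (CH2Cl2, 0 °C) should then give 5.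

Further compounds
F1 | step 3 | 4-[(dimethylamino)methylidene]-3-methoxy-5-oxo-2-(trimethylsilyl)cyclohexa-2,6-dien-1-yl trifluoromethanesulfonate | COC1=C([Si](C)(C)C)C(OS(=O)(=O)C(F)(F)F)=CC(=O)C1=CN(C)C
F2 | step 3 | 4-formyl-5-hydroxy-3-methoxy-2-(trimethylsilyl)phenyl trifluoromethanesulfonate | COc1c([Si](C)(C)C)c(OS(=O)(=O)C(F)(F)F)cc(O)c1C=O
F3 | step 3 | 5-hydroxy-4-(1-hydroxy-3-methylbut-2-en-1-yl)-3-methoxy-2-(trimethylsilyl)phenyl trifluoromethanesulfonate (racemic) | COc1c([Si](C)(C)C)c(OS(=O)(=O)C(F)(F)F)cc(O)c1C(O)C=C(C)C
F4 | step 4 | 6-[(dimethylamino)methylidene]-5-methoxy-2,2-dimethyl-2H-chromen-7(6H)-one | COC1=C2C=CC(C)(C)OC2=CC(=O)C1=CN(C)C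
F5 | step 4 | 7-hydroxy-5-methoxy-2,2-dimethyl-2H-chromene-6-carbaldehyde | COc1c(C=O)c(O)cc2c1C=CC(C)(C)O2
F6 | step 4 | 6-[1-hydroxy-2-(4-methoxyphenyl)ethyl]-5-methoxy-2,2-dimethyl-2H-chromen-7-ol (racemic) | COc1ccc(CC(O)c2c(O)cc3c(c2OC)C=CC(C)(C)O3)cc1
F7 | step 2 | 1,5-bis(benzyloxy)-2,4-dibromo-3-methoxybenzene | COc1c(Br)c(OCc2ccccc2)cc(OCc2ccccc2)c1Br
F8 | step 2 | [4,6-bis(benzyloxy)-2-methoxy-1,3-phenylene]bis(trimethylsilane) | COc1c([Si](C)(C)C)c(OCc2ccccc2)cc(OCc2ccccc2)c1[Si](C)(C)C
F9 | step 2 | 5-methoxy-4,6-bis(trimethylsilyl)benzene-1,3-diol | COc1c([Si](C)(C)C)c(O)cc(O)c1[Si](C)(C)C
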